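| setting | alder | larch | cedar | flask |
|---|---|---|---|---|
| first end groups | 0.54 M | 0.54 M | 0.54 M | 0.54 M |
| second end groups | 0.27 M | 0.41 M | 0.54 M | 0.540 M |
| protic impurity | 0.162 M | 0.162 M | 0.081 M | 0.162 M |
| remark | run made earlier | run made earlier | run made earlier |  |
| time |  |  |  | 5.0 h |

| run | time / h | links / % | first end groups / % |
|---|---|---|---|
| alder | 0.250 | 17 | 84 |
| alder | 0.417 | 20 | 78 |
| alder | 0.667 | 28 | 70 |
| alder | 1.00 | 33 | 67 |
| alder | 2.00 | 37 | 62 |
| alder | 3.00 | 38 | 60 |
| larch | 0.500 | 36 | 70 |
| larch | 1.00 | 48 | 54 |
| larch | 1.50 | 51 | 48 |
| larch | 2.00 | 56 | 45 |
| larch | 2.50 | 54 | 46 |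
| larch | 3.00 | 57 | 44 |
| cedar | 0.250 | 28 | 71 |
| cedar | 0.417 | 38 | 60 |
| cedar | 0.833 | 57 | 42 |
| cedar | 1.50 | 68 | 34 |
| cedar | 3.00 | 75 | 22 |

(scatter of a reading: 1.5 percentage points)

- each molecule carries two end groups: a chain counts once for every two ends that are left, dead ends included; the units are half of the end groups of the two monomers charged
- the earlier runs were read with a standard deviation of 1.5 percentage points

* average number of monomer units in a chain (unreacted monomers counted as chains of one) at 5.0 h
* part of the first end groups that has reacted at 5.0 h

About 76.0 % of the second end groups charged in the alder run stood as links at its last reading, when links had moved by 1 point in the last hour, inside a scatter of 1.5 points. This linking share, plateau links per second end group charged, reads 75.1 % in the larch run at the same first end groups and impurity. In both runs second end groups are the limiting reagent, and my own reckoning carries the share to the flask, which has the same first end groups and impurity: links should approach 76.0 % of the first end groups.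

The time ladder has three rungs. In the cedar run, with equal charges of end groups and half the flask's impurity, first end groups read 60 % at 0.417 h, which as second-order loss gives 0.625 h for a fall to half. In the alder run links flatten by 2.00 h. Late in the flask first end groups near 24.0 %, so the last second end groups link on a longer time, 2.61 h, and 5.0 h is twice that. The flask should therefore stand just under its ceiling. Each link removes two ends, so the ceiling for dp is 4.17.

The forecast says dp 3.9 and c 74.5 %, holding that “the impurity must kill second ends in competition with linking”.

The flask gives dp 3.88 and c 74.2 %.

    first end groups + second end groups ⇌ links + released group (K = 44.0, k = 0.0530 L mol⁻¹ min⁻¹)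
    second end groups + protic impurity → quenched reagent (k = 0.0490 L mol⁻¹ min⁻¹)
    released group → by-product carried off (k = 0.00440 min⁻¹)

At 0.378 h the forward linking step alone uses second end groups 3.5 times as fast as quenching does. The flask also holds 0.133 M of released group at 5.00 h, which no reading showed, and its c then stands 1.8 points under the 76.0 % carried over by the share, rising by 2 points to 76.2 % at 50.0 h.

For a neighbour of the flask, alike but charged with 0.32 M of second end groups, the share gives c of 45.0 % and dp of 2.30. That neighbour gives 45.5 % and 2.33.

(The earlier runs and the new flask were generated by integration on assumed constants.)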